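**Retrosynthetic overview**

1. Target 13 ⇐ acetate 12 by base: deacetylation and thermodynamic inversion at C2 through the enolate, so C2 never needs kinetic control.
2. 12 ⇐ lactone 8 + veratrole 9: benzylic arylation sets C4 from C3, then Friedel–Crafts acylation closes ring B (the cyclohexanone), the only ring of the target that is built; ring A and the pendant ring C are bought arenes.
3. 8 ⇐ keto ester 6 (ketone reduction, lactonisation) ⇐ hemiester 3 + 2-methoxyphenyl acetate 4 (Friedel–Crafts acylation para to OMe).
4. 3 ⇐ meso anhydride 2 + methanol: the key disconnection is the ester C–O bond; forming it at one of the two enantiotopic carbonyls fixes C3, the one stereocentre that needs absolute control. 2 ⇐ meso diacid 1.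
5. Ring order: anhydride ring (step 1, opened in step 2), lactone ring (step 4, opened in step 5), ring B (step 5).

Assumption: (DHQ)2AQN gives hemiester 3 in the (2S,3R) configuration; if the sense is the opposite, its quinidine-derived pseudo-enantiomer (DHQD)2AQN is used and nothing else changes.

**Route**

Step 1
Reactants: 1 meso-2,3-dimethylsuccinic acid
Product: 2 meso-2,3-dimethylsuccinic anhydride [(3R,4S)-3,4-dimethyloxolane-2,5-dione]
Conditions: AcCl (3 equiv), reflux, 2 h; evaporate, strip with toluene
Reagents that add atoms: none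
Why: Cyclodehydration of a 1,4-diacid to the five-membered anhydride via a mixed anhydride; neither stereocentre is touched, so the product stays cis (meso).

Step 2
Reactants: 2 meso-2,3-dimethylsuccinic anhydride
Product: 3 (2S,3R)-4-methoxy-2,3-dimethyl-4-oxobutanoic acid
Conditions: (DHQ)2AQN (10 mol%), MeOH (10 equiv), Et2O, −30 °C; 1 M HCl wash recovers the catalyst
Reagents that add atoms: methanol, CO
Why: Cinchona-alkaloid-catalysed enantioselective alcoholysis (desymmetrisation of a meso cyclic anhydride, general-base catalysis by the quinuclidine nitrogen) forms the ester C–O bond at one enantiotopic carbonyl and so fixes the absolute configuration of both methyl-bearing carbons; the carbon alpha to the free acid becomes C3 of the target.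

Step 3
Reactants: 3 (2S,3R)-4-methoxy-2,3-dimethyl-4-oxobutanoic acid; 4 2-methoxyphenyl acetate
Product: 6 methyl (2R,3S)-4-(3-acetoxy-4-methoxyphenyl)-2,3-dimethyl-4-oxobutanoate, via acid chloride 5 (not isolated)
Conditions: (COCl)2, DMF (cat.), CH2Cl2, 0 °C to rt; evaporate; then 4, AlCl3 (2.5 equiv), CH2Cl2, −10 to 0 °C; NaHCO3 wash
Reagents that add atoms: none
Why: Acid chloride formation followed by Friedel–Crafts acylation, which goes para to the methoxy group because the acetoxy group is the weaker director; no stereocentre is formed, the low temperature protects the centre alpha to the new ketone, and any keto acid formed through ester participation (anhydride pathway, racemic) is removed by the bicarbonate wash.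

Step 4
Reactants: 6 methyl (2R,3S)-4-(3-acetoxy-4-methoxyphenyl)-2,3-dimethyl-4-oxobutanoate
Product: 8 (3R,4S,5S)-5-(3-acetoxy-4-methoxyphenyl)-3,4-dimethyloxolan-2-one, via hydroxy ester 7 (not isolated)
Conditions: NaBH4, CeCl3·7H2O, MeOH, −40 °C; aq. NH4Cl; then CSA (5 mol%), toluene, 50 °C
Reagents that add atoms: none
Why: CeCl3-assisted NaBH4 ketone reduction (Luche type, fast enough at −40 °C to spare the aryl acetate and to outrun enolisation) and acid-catalysed lactonisation (intramolecular transesterification); Felkin–Anh attack gives mainly the carbinol that closes to the trans-4,5 lactone, but this centre is of no consequence because it is ionised in step 5.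

Step 5
Reactants: 8 (3R,4S,5S)-5-(3-acetoxy-4-methoxyphenyl)-3,4-dimethyloxolan-2-one; 9 veratrole
Product: 12 (2R,3R,4R)-4-(3-acetoxy-4-methoxyphenyl)-6,7-dimethoxy-2,3-dimethyl-3,4-dihydronaphthalen-1(2H)-one, via diaryl acid 10 (not isolated), via mixed anhydride 11 (not isolated)
Conditions: 9 (2 equiv), TfOH (20 mol%), HFIP, 0 °C; evaporate; TFAA (3 equiv), CH2Cl2, 0 °C to rt
Reagents that add atoms: none
Why: Proposed new method: a one-pot arylative lactone opening and acylative ring closure in which lactone 8 acts as a latent chiral benzylic cation; TfOH in HFIP ionises the benzylic C–O bond (cation stabilised by the para-methoxy group), the cation sits with C3–H in the aryl plane (least A(1,3) strain), and veratrole attacks through its position para to a methoxy group on the face of the small methyl group, anti to the CH(CH3)CO2H branch (backside attack on the trans-lactone ion pair gives the same face), so that 10 forms with the aryl group and the C3 methyl destined to be cis (1,2-induction sets C4); TFAA then makes mixed anhydride 11, which closes ring B by intramolecular Friedel–Crafts acylation para to a methoxy group of the veratryl ring only, the acetoxy-bearing ring being deactivated; the closest known reaction types are the Friedel–Crafts alkylation/acylation of unsubstituted 4-aryl-butyrolactones with arenes to 4-aryl-1-tetralones and the acid-catalysed diastereoselective arylation of alpha-branched secondary benzylic alcohols, neither shown on a lactone that carries the controlling stereocentre.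

Step 6
Reactants: 12 (2R,3R,4R)-4-(3-acetoxy-4-methoxyphenyl)-6,7-dimethoxy-2,3-dimethyl-3,4-dihydronaphthalen-1(2H)-one
Product: 13 (2S,3R,4R)-4-(3-hydroxy-4-methoxyphenyl)-6,7-dimethoxy-2,3-dimethyl-3,4-dihydronaphthalen-1(2H)-one
Conditions: K2CO3 (3 equiv), MeOH, 40 °C, N2; aq. NH4Cl
Reagents that add atoms: none
Why: Base-mediated transesterification (Zemplén-type deacetylation) and thermodynamic epimerisation through the enolate; C2 settles as S because the trans (equatorial) 2-methyl avoids the 1,3-diaxial clash that the cis (axial) 2-methyl has with the pseudoaxial C4 aryl group.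

**Compound list**

1 | meso-2,3-dimethylsuccinic acid [(2R,3S)-2,3-dimethylbutanedioic acid] | OC(=O)[C@H](C)[C@H](C)C(=O)O | starting material
2 | meso-2,3-dimethylsuccinic anhydride [(3R,4S)-3,4-dimethyloxolane-2,5-dione] | O=C1[C@H](C)[C@H](C)C(=O)O1 | intermediate
3 | (2S,3R)-4-methoxy-2,3-dimethyl-4-oxobutanoic acid | COC(=O)[C@H](C)[C@H](C)C(=O)O | intermediate
4 | 2-methoxyphenyl acetate (guaiacol acetate) | COc1ccccc1OC(C)=O | starting material
5 | methyl (2R,3S)-4-chloro-2,3-dimethyl-4-oxobutanoate (acid chloride) | COC(=O)[C@H](C)[C@H](C)C(Cl)=O | intermediate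
6 | methyl (2R,3S)-4-(3-acetoxy-4-methoxyphenyl)-2,3-dimethyl-4-oxobutanoate | COC(=O)[C@H](C)[C@H](C)C(=O)c1ccc(OC)c(OC(C)=O)c1 | intermediate
7 | methyl (2R,3S,4S)-4-(3-acetoxy-4-methoxyphenyl)-4-hydroxy-2,3-dimethylbutanoate (major carbinol epimer; the other converges) | COC(=O)[C@H](C)[C@H](C)[C@H](O)c1ccc(OC)c(OC(C)=O)c1 | intermediate
8 | (3R,4S,5S)-5-(3-acetoxy-4-methoxyphenyl)-3,4-dimethyloxolan-2-one (3,4-cis, 4,5-trans lactone) | O=C1[C@H](C)[C@H](C)[C@@H](c2ccc(OC)c(OC(C)=O)c2)O1 | intermediate
9 | veratrole (1,2-dimethoxybenzene) | COc1ccccc1OC | starting material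
10 | (2R,3R,4S)-4-(3-acetoxy-4-methoxyphenyl)-4-(3,4-dimethoxyphenyl)-2,3-dimethylbutanoic acid | OC(=O)[C@H](C)[C@H](C)[C@H](c1ccc(OC)c(OC(C)=O)c1)c1ccc(OC)c(OC)c1 | intermediate
11 | (2R,3R,4S)-4-(3-acetoxy-4-methoxyphenyl)-4-(3,4-dimethoxyphenyl)-2,3-dimethylbutanoic trifluoroacetic anhydride | O=C(OC(=O)C(F)(F)F)[C@H](C)[C@H](C)[C@H](c1ccc(OC)c(OC(C)=O)c1)c1ccc(OC)c(OC)c1 | intermediate
12 | (2R,3R,4R)-4-(3-acetoxy-4-methoxyphenyl)-6,7-dimethoxy-2,3-dimethyl-3,4-dihydronaphthalen-1(2H)-one (2,3-cis, 3,4-cis) | COc1ccc([C@@H]2c3cc(OC)c(OC)cc3C(=O)[C@H](C)[C@@H]2C)cc1OC(C)=O | intermediate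
13 | (2S,3R,4R)-4-(3-hydroxy-4-methoxyphenyl)-6,7-dimethoxy-2,3-dimethyl-3,4-dihydronaphthalen-1(2H)-one (2,3-trans, 3,4-cis; CNP0170223.1) | COc1ccc([C@@H]2c3cc(OC)c(OC)cc3C(=O)[C@@H](C)[C@@H]2C)cc1O | target

**Totals and risks**

Total step count: 6. Longest linear sequence: 6 (1 to 13); 4 and 9 are bought and enter in steps 3 and 5.

The three steps most likely to fail:

Step 5 (the proposed new step). The risks are the sense and level of facial selectivity at C4 (a branch of secondary-alkyl size against methyl may give only moderate dr, so 12 is purified by crystallisation or chromatography), loss of the C3 proton from the cation (styrene formation would scramble C3, hence low temperature and excess arene), and acylation of surplus veratrole in the second stage. The fallback uses known reactions stepwise and swaps the order in which the two aryl groups arrive, which inverts C4 for a given facial preference, so whichever face the arene prefers, one of the two orders leads to 10. It sets out from acid chloride 5. AlCl3-mediated Friedel–Crafts acylation of veratrole 9 in CH2Cl2 at −10 °C gives methyl (2R,3S)-4-(3,4-dimethoxyphenyl)-2,3-dimethyl-4-oxobutanoate F1. NaBH4 in MeOH at 0 °C reduces it to methyl (2R,3S,4S)-4-(3,4-dimethoxyphenyl)-4-hydroxy-2,3-dimethylbutanoate F2. The free benzylic alcohol is then used in the established FeCl3-catalysed (10 mol%) Friedel–Crafts benzylation with 2-methoxyphenyl acetate 4 as co-solvent, giving methyl (2R,3R,4S)-4-(3-acetoxy-4-methoxyphenyl)-4-(3,4-dimethoxyphenyl)-2,3-dimethylbutanoate F3, whose diastereomers are separated at this stage. LiOH in aqueous THF gives (2R,3R,4R)-4-(3,4-dimethoxyphenyl)-4-(3-hydroxy-4-methoxyphenyl)-2,3-dimethylbutanoic acid F4, and Ac2O/pyridine with aqueous work-up re-acetylates the phenol. The fallback comes back to the route at 10, which is then closed with TFAA through 11 to 12 as a separate, ordinary intramolecular Friedel–Crafts acylation.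

Step 3. The risks are epimerisation alpha to the new ketone under AlCl3 (this is C3, the centre the whole route depends on), ester participation leading to the anhydride, and acetate cleavage. The fallback avoids the Lewis acid and sets out from acid chloride 5. Commercial 5-bromo-2-methoxyphenol is acetylated (Ac2O, pyridine) to 5-bromo-2-methoxyphenyl acetate F5. CoBr2-catalysed zinc insertion (Zn dust, MeCN) converts it into (3-acetoxy-4-methoxyphenyl)zinc bromide F6. Negishi-type acylation of F6 with 5 under Pd(PPh3)4 (2 mol%) in THF at 0 °C, under neutral conditions, comes back to the route at 6.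

Step 4. The risks are partial loss of the aryl acetate under borohydride in methanol and incomplete lactonisation. The fallback accepts the deacetylation instead of fighting it and sets out from 6. NaBH4 in MeOH at 0 °C is followed, only after the ketone is consumed, by K2CO3 to complete acetate removal, giving methyl (2R,3S,4S)-4-hydroxy-4-(3-hydroxy-4-methoxyphenyl)-2,3-dimethylbutanoate F7. CSA in toluene closes it to (3R,4S,5S)-5-(3-hydroxy-4-methoxyphenyl)-3,4-dimethyloxolan-2-one F8. Ac2O/pyridine re-acetylates the phenol, and the fallback comes back to the route at 8.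

**Further compounds**

F1 | step 5 | methyl (2R,3S)-4-(3,4-dimethoxyphenyl)-2,3-dimethyl-4-oxobutanoate | COC(=O)[C@H](C)[C@H](C)C(=O)c1ccc(OC)c(OC)c1
F2 | step 5 | methyl (2R,3S,4S)-4-(3,4-dimethoxyphenyl)-4-hydroxy-2,3-dimethylbutanoate | COC(=O)[C@H](C)[C@H](C)[C@H](O)c1ccc(OC)c(OC)c1
F3 | step 5 | methyl (2R,3R,4S)-4-(3-acetoxy-4-methoxyphenyl)-4-(3,4-dimethoxyphenyl)-2,3-dimethylbutanoate | COC(=O)[C@H](C)[C@H](C)[C@H](c1ccc(OC)c(OC(C)=O)c1)c1ccc(OC)c(OC)c1
F4 | step 5 | (2R,3R,4R)-4-(3,4-dimethoxyphenyl)-4-(3-hydroxy-4-methoxyphenyl)-2,3-dimethylbutanoic acid | OC(=O)[C@H](C)[C@H](C)[C@H](c1ccc(OC)c(O)c1)c1ccc(OC)c(OC)c1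
F5 | step 3 | 5-bromo-2-methoxyphenyl acetate | COc1ccc(Br)cc1OC(C)=O
F6 | step 3 | (3-acetoxy-4-methoxyphenyl)zinc bromide | COc1ccc([Zn]Br)cc1OC(C)=O
F7 | step 4 | methyl (2R,3S,4S)-4-hydroxy-4-(3-hydroxy-4-methoxyphenyl)-2,3-dimethylbutanoate | COC(=O)[C@H](C)[C@H](C)[C@H](O)c1ccc(OC)c(O)c1
F8 | step 4 | (3R,4S,5S)-5-(3-hydroxy-4-methoxyphenyl)-3,4-dimethyloxolan-2-one | O=C1[C@H](C)[C@H](C)[C@@H](c2ccc(OC)c(O)c2)O1
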